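**Remark on the target:** the name is read as 3,5,8,4'-tetrahydroxy-7-methoxyflavone acetylated on O8 only; the molecule is achiral, so no configuration has to be set.

## Structural features

The target is a flavonol: a 4H-chromen-4-one in which the benzo ring A and the pyranone ring C share the C4a–C8a bond, with a 4-hydroxyphenyl ring B joined to C2 by a single C–C bond. There is no stereocentre, so no stereocentres stand next to each other and the whole problem is one of regiochemistry and of telling oxygen atoms apart. Ring A carries oxygen on every carbon but C6: a hydroxyl on C5 hydrogen-bonded to the C4 carbonyl, a methoxy group on C7, the acetate on C8 and the ring oxygen O1 on C8a, while ring C adds the enolic hydroxyl on C3. The fragile groups are the aryl acetate, which is lost to any alkoxide, hydroxide or nucleophilic amine and so must go on after the last basic step, and the 5,8-dioxygenated ring A, a hydroquinone in disguise that is oxidised easily to the 5,8-quinone once both oxygens are free in basic, aerated solution. The real difficulty is not the fifteen-carbon skeleton but the five oxygens, which must end as one acetate (O8), one methyl ether (O7) and three free hydroxyls (O3, O5, O4'), together with the need to bring an oxygen onto C3. The key step exploits the fact that O1 on C8a and the methoxy oxygen on C7 both flank the C8 oxygen, with the C5 oxygen para to it. Ring A is therefore a 2,6-dimethoxyhydroquinone in which one of two equivalent methoxy oxygens has become O1, and attack of that oxygen on an activated ynone carbon (the future C2) closes ring C and leaves iodine on C3. A second feature is used at the end: the hydrogen bond from the 5-hydroxyl to the C4 carbonyl makes O5 far less reactive than O8, so O8 alone can be acetylated.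

## Logic of the disconnections

13 ⇒ 12. The two O–CH2Ph bonds on O3 and O4' are cut. The acetate on O8 tolerates neither base nor nucleophile, so the last step has to be neutral, and hydrogenolysis is. The gain is that the three free hydroxyls of 13 never have to be told apart from O8. The demand is that nothing else in 12 is reduced and that the solvent cannot transesterify the acetate.

12 ⇒ 11. The O8–acetyl bond is cut. In 11 the C5 hydroxyl is tied to the C4 carbonyl and the C8 hydroxyl is an ordinary phenol, so the flavone differentiates the two hydroquinone oxygens by itself and no separate protecting group is needed. The demand on the forward step is mono-acylation with one equivalent of anhydride and without an acyl-transfer catalyst.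

11 ⇒ 8 + 9. The C3–O bond is cut back to the C3–I bond, and the two acetyl groups on O5 and O8 are restored. The basic alcohol medium of the coupling removes both esters anyway (through 10), so deprotection costs no step. The gain is that the 3-oxygen and its benzyl group come from one cheap reagent. The demand is a copper-catalysed C–O coupling on an alkenyl iodide flanked by a carbonyl and an aryl group, run with 9 in large excess so that the phenoxides set free in the flask do not compete, and under argon because 10 and 11 are hydroquinones.

8 ⇒ 6 (key disconnection). The O1–C2 bond and the C3–I bond are cut, and the methyl group is put back on the oxygen that becomes O1. Ring C opens to an ynone, and ring A becomes a benzene carrying two methoxy and two acetoxy groups derived from a symmetric precursor. The atom mapping was checked: the methoxy ortho to the ketone of 6 supplies O1, the acetate between the two methoxy groups ends on C8, the acetate ortho to the ketone on C5, and the remaining methoxy on C7. The forward step needs three things: 6-endo closure, closure through the ether oxygen and not through O5, and iodine on the alkyne and not on an arene. Acetyl on O5 serves the second and third needs, since an ether at O5 would be a competing nucleophile and would make ring A too electron-rich.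

6 ⇒ 4 + 5. The bonds from the carbonyl carbon to ring A (C4–C4a) and to the alkyne (C4–C3) are cut, and the carbonyl carbon is supplied as a C1 gas. Three simple components replace the whole C6–C3–C6 chain. The demand is that carbonyl insertion outruns direct aryl–alkyne coupling and that only a tertiary amine is present. A secondary amine would free the O5 phenol next to the ketone, which would then close ring C through the wrong oxygen.

4 ⇒ 3. The C–I bond is cut. The two ring CH positions of 3 are equivalent by symmetry, so one substitution fixes the entire 5,7,8 pattern without a regiochemical choice. The demand is mono-iodination.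

3 ⇒ 1. The two O–acetyl bonds are cut and the ring is oxidised back to the commercial quinone 1. Reduction and acetylation are run in one flask through 2, so the air-sensitive hydroquinone is never handled.

## Other disconnections considered

Alternative 1: Ring A is cut at C4a–C5 and C8–C8a. In the forward direction the silyloxyfuran A2 (the silyl dienol ether of a tetronate) adds in a Diels–Alder reaction across the triple bond of the bromoalkynone A3. The oxygen bridge of the adduct opens at the bridgehead carrying the silyloxy group, and loss of the other bridgehead proton gives the arene A1 with a free 8-hydroxyl, silylated O5, bromine on the future C8a and a benzyloxyacetyl chain on C4a. Ring C would follow by C-aroylation of the ketone α-carbon and copper-mediated intramolecular O-arylation at the C–Br bond.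
- In its favour: all ring A oxygens are different from the start. O8 is the only free hydroxyl of A1, so the acetate or an orthogonal group can go on with no selectivity question. On this point it is better than the chosen plan, which relies on the hydrogen bond to C4=O.
- Also in its favour: the 3-oxygen is carried in by A3, so no C–O coupling at C3 is needed, again a point in which it is better. The position of the C6 hydrogen is equally secure in both plans.
- Against it: A2 is hydrolytically labile and A3 is a sensitive electrophile. Both the orientation of the cycloaddition and the direction of bridge opening must go one way. Ring C still needs two bond constructions under base, which an aryl acetate cannot survive, so O8 would need a temporary group and the acetate would still arrive near the end. The O-arylation would take place on a bromide flanked on both sides.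
- Step economy: two reagents to prepare, then cycloaddition, protection, aroylation, ring closure, deprotection, acetylation, desilylation and hydrogenolysis. That is clearly more than seven steps, against a ring A that the chosen plan buys ready-made.

Alternative 2: Ring C is cut at C3–C4 and O1–C2 in one operation. Irradiation of the benzodioxinone A5 expels its ketal carbon as a ketone and gives the quinoketene A7. The nucleophilic carbon of the enol silane A6 attacks the ketene carbon (C3–C4), the ring carbonyl oxygen closes onto the silyloxy carbon (O1–C2), and acid removes silanol to give the flavone A4.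
- In its favour: it is the most convergent of the four plans, with two bonds formed in one step and rings A and B, the 3-benzyloxy group and the 8-acetate all in place. A4 would need only one hydrogenolysis to reach the target. The endgame is therefore better than that of the chosen plan: no copper coupling, no selective acetylation, no free hydroquinone. O5 may be a simple benzyl ether here, which is at least equal.
- Against it: A5 requires a salicylic acid with four differently substituted oxygens. The differentiation problem is moved to the start, not solved, and no symmetric commercial precursor exists. The aryl acetate of A5 is itself photolabile (photo-Fries rearrangement) at wavelengths that open the dioxinone. Capture of A7 by alcohols and amines is well-trodden, whereas C–C bond formation with a trisubstituted, α-oxygenated enol silane followed by ring closure is less secure and competes with ketene dimerisation.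
- Step economy: the convergent end is shorter, but the total count is expected to be higher because of the synthesis of A5.

Alternative 3: Ring C is cut at C3–C4 only, leading to the dialdehyde A9. A triazolium-derived carbene converts the aromatic aldehyde into an acyl anion equivalent that adds to the aliphatic aldehyde and gives the trans dihydroflavonol A8. Both stereocentres would be erased later by dehydrogenation to the flavonol.
- In its favour: it is metal-free, and the C3 oxygen arises directly from an aldehyde oxygen, so no functionalisation of C3 is needed. On this point it is better than the chosen plan. Neither plan has a lasting stereochemical problem, which makes them equal there.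
- Against it: the aliphatic aldehyde of A9 is the more electrophilic one. Carbene addition there leads either to the regioisomeric ketol or, by expulsion of the α-aryloxy group, to internal redox chemistry that destroys the ether link. A9 is also an enolisable α-aryl-α-aryloxy aldehyde of doubtful stability.
- Decisive for this target: A8 carries three methyl ethers. O5 could be freed with chelation control, but there is no dependable way to free O8 while O7 stays methylated, and without a free 8-hydroxyl there is no 8-acetate. The chosen plan avoids this because O7 is the only methyl ether it ever keeps.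
- Step economy: about as long up to A8, then longer (oxidation, two demethylations, acetylation, hydrogenolysis), with one step lacking a basis for selectivity.

Key step: step 4

## Route

Step 1
Reactants: 1 2,6-dimethoxy-1,4-benzoquinone
Product: 3 2,6-dimethoxy-1,4-phenylene diacetate, via 2,6-dimethoxyhydroquinone 2 (not isolated)
Conditions: Zn dust, Ac2O, NaOAc, 60 °C
Reagents that add atoms: acetic anhydride, CC(=O)OC(C)=O
Why: Reductive acetylation: zinc reduces the quinone to the hydroquinone 2 (present as its zinc phenoxide), which is acetylated at once on both oxygens, so the oxidation-prone hydroquinone is never exposed to air.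

Step 2
Reactants: 3 2,6-dimethoxy-1,4-phenylene diacetate
Product: 4 2-iodo-3,5-dimethoxy-1,4-phenylene diacetate
Conditions: NIS (1.05 equiv), CF3CO2H (0.2 equiv), MeCN, rt, dark
Reagents that add atoms: N-iodosuccinimide, O=C1CCC(=O)N1I
Why: Electrophilic aromatic iodination with acid-activated NIS; the two ring CH positions are equivalent and each is ortho to one methoxy and para to the other, so a single regioisomer should form, and the first iodine slows a second substitution.

Step 3
Reactants: 4 2-iodo-3,5-dimethoxy-1,4-phenylene diacetate; 5 1-(benzyloxy)-4-ethynylbenzene
Product: 6 2-{3-[4-(benzyloxy)phenyl]propioloyl}-3,5-dimethoxy-1,4-phenylene diacetate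
Conditions: CO (1 atm), PdCl2(PPh3)2 (5 mol%), CuI (2 mol%), Et3N, THF, rt
Reagents that add atoms: carbon monoxide, [C-]#[O+]
Why: Carbonylative Sonogashira coupling: zerovalent palladium inserts into the C–I bond, CO insertion gives the aroyl-palladium species, and the copper acetylide of 5 transmetalates before reductive elimination to the ynone. The two ortho substituents slow direct alkynylation relative to CO insertion, and the tertiary amine leaves the aryl acetates intact.

Step 4
Reactants: 6 2-{3-[4-(benzyloxy)phenyl]propioloyl}-3,5-dimethoxy-1,4-phenylene diacetate
Product: 8 5,8-diacetoxy-4'-(benzyloxy)-3-iodo-7-methoxyflavone, via O-methyloxonium chloride 7 (not isolated)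
Conditions: ICl (1.3 equiv), CH2Cl2, −78 °C to rt; aq. Na2S2O3
Reagents that add atoms: iodine monochloride, ICl
Why: ICl delivers electrophilic iodine to the triple bond of 6 and gives an iodonium species whose positive charge sits on the carbon that becomes C2, because the 4-benzyloxyphenyl group stabilises it and the acyl group disfavours charge on C3. The methoxy oxygen ortho to the ketone attacks that carbon anti to iodine and closes ring C in the 6-endo-dig mode to the oxonium salt 7; chloride then removes the methyl group by SN2 attack, CH3Cl leaves and the neutral pyranone 8 results. The closest known reaction type is the ICl-induced iodocyclisation of 2-methoxyaryl alkynyl ketones to 3-iodochromones. No stereocentre is formed. Three selectivities are needed: (a) of the two oxygens ortho to the ketone only the ether oxygen is nucleophilic, the O5 acetate oxygen being deactivated by its own carbonyl, so closure uses the C8a oxygen and the 5,7,8 pattern is fixed; (b) 5-exo attack at the carbon next to the carbonyl would lead to an aurone-type ring but requires positive charge beside the carbonyl and is disfavoured; (c) the alkyne must react before the arenes, which the two acetates and the ketone on ring A, the low temperature and the small excess of ICl should secure.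

Step 5
Reactants: 8 5,8-diacetoxy-4'-(benzyloxy)-3-iodo-7-methoxyflavone; 9 benzyl alcohol
Product: 11 3,4'-bis(benzyloxy)-5,8-dihydroxy-7-methoxyflavone, via 4'-(benzyloxy)-5,8-dihydroxy-3-iodo-7-methoxyflavone 10 (not isolated)
Conditions: CuI (10 mol%), 1,10-phenanthroline (20 mol%), Cs2CO3 (3.5 equiv), 9/toluene (1:1), 110 °C, Ar; aq. NH4Cl
Reagents that add atoms: none
Why: Ullmann-type copper-catalysed C–O coupling of the alkenyl iodide with a primary alcohol; cesium benzyl alkoxide first transesterifies both aryl acetates (giving 10 as its cesium phenoxide and benzyl acetate), and the large excess of 9 keeps the freed phenoxides from acting as coupling partners. Argon and a mildly acidic work-up protect the hydroquinone.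

Step 6
Reactants: 11 3,4'-bis(benzyloxy)-5,8-dihydroxy-7-methoxyflavone
Product: 12 3,4'-bis(benzyloxy)-5-hydroxy-7-methoxyflavon-8-yl acetate
Conditions: Ac2O (1.05 equiv), pyridine (1.5 equiv), CH2Cl2, 0 °C, Ar
Reagents that add atoms: acetic anhydride, CC(=O)OC(C)=O
Why: Chemoselective O-acylation: the 5-hydroxyl is held in a strong hydrogen bond to the C4 carbonyl and is the less acidic and less nucleophilic phenol, whereas the 8-hydroxyl is free, so one equivalent of anhydride at 0 °C without an acyl-transfer catalyst should acetylate O8 only.

Step 7
Reactants: 12 3,4'-bis(benzyloxy)-5-hydroxy-7-methoxyflavon-8-yl acetate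
Product: 13 pollenitin 8-acetate (3,5-dihydroxy-2-(4-hydroxyphenyl)-7-methoxy-4-oxo-4H-chromen-8-yl acetate)
Conditions: H2 (1 atm), 10% Pd/C, EtOAc/THF, rt
Reagents that add atoms: none
Why: Heterogeneous hydrogenolysis of the two benzyl ethers on O3 and O4'; the aryl acetate, the methyl ether and the tetrasubstituted conjugated C2=C3 bond are inert under these neutral conditions, and the aprotic solvent excludes transesterification of the acetate.

## Compound list

1 | 2,6-dimethoxy-1,4-benzoquinone | COC1=CC(=O)C=C(OC)C1=O | starting material
2 | 2,6-dimethoxybenzene-1,4-diol (2,6-dimethoxyhydroquinone; zinc phenoxide in the flask, not isolated) | COc1cc(O)cc(OC)c1O | intermediate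
3 | 2,6-dimethoxy-1,4-phenylene diacetate | COc1cc(OC(C)=O)cc(OC)c1OC(C)=O | intermediate
4 | 2-iodo-3,5-dimethoxy-1,4-phenylene diacetate | COc1cc(OC(C)=O)c(I)c(OC)c1OC(C)=O | intermediate
5 | 1-(benzyloxy)-4-ethynylbenzene | C#Cc1ccc(OCc2ccccc2)cc1 | starting material
6 | 2-{3-[4-(benzyloxy)phenyl]propioloyl}-3,5-dimethoxy-1,4-phenylene diacetate | COc1cc(OC(C)=O)c(C(=O)C#Cc2ccc(OCc3ccccc3)cc2)c(OC)c1OC(C)=O | intermediate
7 | 5,8-diacetoxy-2-[4-(benzyloxy)phenyl]-3-iodo-7-methoxy-1-methyl-4-oxo-4H-chromen-1-ium chloride (not isolated) | COc1cc(OC(C)=O)c2C(=O)C(I)=C(c3ccc(OCc4ccccc4)cc3)[O+](C)c2c1OC(C)=O.[Cl-] | intermediate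
8 | 5,8-diacetoxy-4'-(benzyloxy)-3-iodo-7-methoxyflavone | COc1cc(OC(C)=O)c2c(=O)c(I)c(-c3ccc(OCc4ccccc4)cc3)oc2c1OC(C)=O | intermediate
9 | benzyl alcohol | OCc1ccccc1 | starting material
10 | 4'-(benzyloxy)-5,8-dihydroxy-3-iodo-7-methoxyflavone (cesium phenoxide in the flask, not isolated) | COc1cc(O)c2c(=O)c(I)c(-c3ccc(OCc4ccccc4)cc3)oc2c1O | intermediate
11 | 3,4'-bis(benzyloxy)-5,8-dihydroxy-7-methoxyflavone | COc1cc(O)c2c(=O)c(OCc3ccccc3)c(-c3ccc(OCc4ccccc4)cc3)oc2c1O | intermediate
12 | 3,4'-bis(benzyloxy)-5-hydroxy-7-methoxyflavon-8-yl acetate | COc1cc(O)c2c(=O)c(OCc3ccccc3)c(-c3ccc(OCc4ccccc4)cc3)oc2c1OC(C)=O | intermediate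
13 | pollenitin 8-acetate | COc1cc(O)c2c(=O)c(O)c(-c3ccc(O)cc3)oc2c1OC(C)=O | target

## Step count and least certain steps

Total: 7 steps. Longest linear sequence: 7 steps (1 to 13); 5 and 9 are purchased and enter in steps 3 and 5.

**Step 4 (key step).** The most likely failure is delivery of iodine to an electron-rich arene (C6 of ring A or the position ortho to the benzyloxy group), or simple addition of ICl across the triple bond. Closure may be slow because the attacking methoxy group is flanked on both sides and the ketone is twisted out of the plane of ring A. The fallback separates ring closure from iodination. Setting out from 6, MgI2·OEt2 in toluene/Et2O at 60 °C cleaves only the methyl ether that can chelate to the ketone; iodide can break an O–alkyl bond but not the acetates. The magnesium phenoxide so formed adds to the ynone in the 6-endo sense and should give 5,8-diacetoxy-4'-(benzyloxy)-7-methoxyflavone F1. Iodination of C3 with I2 and (NH4)2Ce(NO3)6 in MeCN then comes back to the route at 8.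

**Step 5.** The most likely failure is interference by the phenoxides liberated in the flask: self-arylation at C3, sequestration of copper by the 5-oxido-4-keto unit, and base-induced opening of the pyranone or reductive loss of iodine in the hot alkoxide medium. The fallback masks the phenols before the coupling. Setting out from 8, K2CO3 in MeOH/THF at 0 °C under argon removes both acetates and 10 is isolated. NaH and chloromethyl methyl ether in DMF convert both phenols into acetals, giving 2-[4-(benzyloxy)phenyl]-3-iodo-7-methoxy-5,8-bis(methoxymethoxy)-4H-chromen-4-one F2. The copper-catalysed coupling with 9 then meets a neutral substrate and should give 3-(benzyloxy)-2-[4-(benzyloxy)phenyl]-7-methoxy-5,8-bis(methoxymethoxy)-4H-chromen-4-one F3. HCl in MeOH/THF cleaves both acetals and the route is rejoined at 11.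

**Step 3.** The most likely failure is direct, non-carbonylative coupling or oxidative dimerisation of the alkyne, because oxidative addition and transmetalation at the doubly ortho-substituted, electron-rich iodide are slow. Premature loss of the acetate next to the new ketone would be followed by closure through the wrong oxygen. The fallback brings in the carbonyl carbon without CO and without 4. Setting out from 3, Rieche formylation (Cl2CHOCH3, TiCl4, CH2Cl2, 0 °C) at the same ring position should give 2-formyl-3,5-dimethoxy-1,4-phenylene diacetate F4. Pinnick oxidation (NaClO2, NaH2PO4, 2-methyl-2-butene) gives 3,6-diacetoxy-2,4-dimethoxybenzoic acid F5, and oxalyl chloride with catalytic DMF gives 3,6-diacetoxy-2,4-dimethoxybenzoyl chloride F6. Acyl Sonogashira coupling of this chloride with 5 (PdCl2(PPh3)2, CuI, Et3N, THF, rt) comes back to the route at 6.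

**Step 6.** The most likely failure is over-acylation at O5 or incomplete discrimination between the two phenols, together with aerial oxidation of the hydroquinone while base is present. The fallback blocks O5 covalently instead of relying on rate differences. Setting out from 11, BF3·OEt2 in CH2Cl2 converts the 5-hydroxy-4-keto unit into its cyclic chelate, 3,4'-bis(benzyloxy)-8-hydroxy-7-methoxyflavone 5-O,4-O-difluoroborate F7. The one remaining hydroxyl is then acetylated without restraint (Ac2O, pyridine, DMAP) to give 8-acetoxy-3,4'-bis(benzyloxy)-7-methoxyflavone 5-O,4-O-difluoroborate F8. Warming in MeOH breaks the B–O bonds and arrives at 12.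

## Further compounds

F1 | step 4 | 5,8-diacetoxy-4'-(benzyloxy)-7-methoxyflavone | COc1cc(OC(C)=O)c2c(=O)cc(-c3ccc(OCc4ccccc4)cc3)oc2c1OC(C)=O
F2 | step 5 | 2-[4-(benzyloxy)phenyl]-3-iodo-7-methoxy-5,8-bis(methoxymethoxy)-4H-chromen-4-one | COc1cc(OCOC)c2c(=O)c(I)c(-c3ccc(OCc4ccccc4)cc3)oc2c1OCOC
F3 | step 5 | 3-(benzyloxy)-2-[4-(benzyloxy)phenyl]-7-methoxy-5,8-bis(methoxymethoxy)-4H-chromen-4-one | COc1cc(OCOC)c2c(=O)c(OCc3ccccc3)c(-c3ccc(OCc4ccccc4)cc3)oc2c1OCOC
F4 | step 3 | 2-formyl-3,5-dimethoxy-1,4-phenylene diacetate | COc1cc(OC(C)=O)c(C=O)c(OC)c1OC(C)=O
F5 | step 3 | 3,6-diacetoxy-2,4-dimethoxybenzoic acid | COc1cc(OC(C)=O)c(C(=O)O)c(OC)c1OC(C)=O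
F6 | step 3 | 3,6-diacetoxy-2,4-dimethoxybenzoyl chloride | COc1cc(OC(C)=O)c(C(=O)Cl)c(OC)c1OC(C)=O
F7 | step 6 | 3,4'-bis(benzyloxy)-8-hydroxy-7-methoxyflavone 5-O,4-O-difluoroborate (cyclic BF2 chelate) | COc1cc2O[B-](F)(F)[O+]=C3C(OCc4ccccc4)=C(c4ccc(OCc5ccccc5)cc4)Oc(c1O)c23
F8 | step 6 | 8-acetoxy-3,4'-bis(benzyloxy)-7-methoxyflavone 5-O,4-O-difluoroborate (cyclic BF2 chelate) | COc1cc2O[B-](F)(F)[O+]=C3C(OCc4ccccc4)=C(c4ccc(OCc5ccccc5)cc4)Oc(c1OC(C)=O)c23
A1 | alternative 1 | 2-(benzyloxy)-1-[2-bromo-6-(tert-butyldimethylsilyloxy)-3-hydroxy-4-methoxyphenyl]ethan-1-one | COc1cc(O[Si](C)(C)C(C)(C)C)c(C(=O)COCc2ccccc2)c(Br)c1O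
A2 | alternative 1 | tert-butyl[(4-methoxyfuran-2-yl)oxy]dimethylsilane | COc1coc(O[Si](C)(C)C(C)(C)C)c1
A3 | alternative 1 | 1-(benzyloxy)-4-bromobut-3-yn-2-one | BrC#CC(=O)COCc1ccccc1
A4 | alternative 2 | 8-acetoxy-3,5,4'-tris(benzyloxy)-7-methoxyflavone | COc1cc(OCc2ccccc2)c2c(=O)c(OCc3ccccc3)c(-c3ccc(OCc4ccccc4)cc3)oc2c1OC(C)=O
A5 | alternative 2 | 5-(benzyloxy)-7-methoxy-2,2-dimethyl-4-oxo-4H-1,3-benzodioxin-8-yl acetate | COc1cc(OCc2ccccc2)c2C(=O)OC(C)(C)Oc2c1OC(C)=O
A6 | alternative 2 | (Z)-{[2-(benzyloxy)-1-[4-(benzyloxy)phenyl]ethenyl]oxy}trimethylsilane | C[Si](C)(C)O/C(=C\OCc1ccccc1)c1ccc(OCc2ccccc2)cc1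
A7 | alternative 2 | 4-(benzyloxy)-2-methoxy-6-oxo-5-(oxomethylidene)cyclohexa-1,3-dien-1-yl acetate (quinoketene) | O=C=C1C(=O)C(OC(C)=O)=C(OC)C=C1OCc1ccccc1
A8 | alternative 3 | rac-(2R,3R)-2-[4-(benzyloxy)phenyl]-3-hydroxy-5,7,8-trimethoxychroman-4-one (trans, one enantiomer drawn) | c1ccccc1COc1ccc(cc1)[C@@H]1[C@H](C(=O)c2c(OC)cc(OC)c(OC)c2O1)O
A9 | alternative 3 | rac-2-{1-[4-(benzyloxy)phenyl]-2-oxoethoxy}-3,4,6-trimethoxybenzaldehyde | COc1cc(OC)c(C=O)c(OC(C=O)c2ccc(OCc3ccccc3)cc2)c1OC
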